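**Strategy.** The ten-membered ring is opened at C1–C2. C1(O)–C2H2–C3(O) in the carbocycle is the aldol pattern of a C3 methyl ketone and a C1 aldehyde, and C1 hangs on the fully substituted C10, so the aldehyde cannot enolise. One intramolecular aldol addition therefore closes the ring, forms C1–C2 and sets the C1 carbinol that later becomes the 1,10-epoxide by inversion. The precursor is an open-chain Z-enone methyl ketone (C2–C6, from (S)-carvone, which also supplies C7) carrying the C8 senecioate, a C9 silyl ether and a free tertiary C10 hydroxyl next to the aldehyde.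

Key step: step 13

**Remarks on the chemistry (they govern the design).**
- Ring locants C1–C10 of 26 are used for all compounds; C7 bears the isopropenyl group, and O8, O9, O10 are the oxygens on those carbons.
- Geometric analysis shows that the C1 carbinol which closes to the cis 1,10-epoxide by inversion is the chelate (Cram) adduct, not the Felkin–Anh adduct. The C10 hydroxyl is therefore left free so that its lithium alkoxide can hold the aldehyde oxygen.
- A 9,10-acetonide could only be removed with acid after the 4,5-epoxide exists, and a C8 silyl ether would have to be exchanged next to a free C9 hydroxyl. The senecioate is therefore installed early, and O9 carries its own silyl group.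
- C1 is activated only after C3 has been reduced, because a β-sulfonyloxy ketone would eliminate.

**Route**

Step 1
Reactants: 1 prop-2-yn-1-ol
Product: 3 (E)-3-iodo-2-methylprop-2-en-1-ol, via alkenylalane 2 (not isolated)
Conditions: Me3Al (3 equiv), (C5H5)2ZrCl2 (0.25 equiv), CH2Cl2, 0 °C to rt; then I2, THF, −30 °C; aq. Na2S2O3, Rochelle salt
Reagents that add atoms: trimethylaluminium, C[Al](C)C; iodine, II
Why: Negishi zirconium-catalysed carboalumination adds CH3 and aluminium syn across the alkyne with aluminium at the terminus, and iodinolysis of the C–Al bond goes with retention, so the E-iodide that becomes C9=C10(CH3)–C1 should result.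

Step 2
Reactants: 3 (E)-3-iodo-2-methylprop-2-en-1-ol
Product: 4 (E)-tert-butyl[(3-iodo-2-methylprop-2-en-1-yl)oxy]dimethylsilane
Conditions: TBSCl, imidazole, DMF, 0 °C to rt
Reagents that add atoms: tert-butylchlorodimethylsilane, CC(C)(C)[Si](C)(C)Cl
Why: Imidazole-promoted silylation of the primary alcohol masks the future C1 hydroxyl through the chromium coupling and the C8 acylation.

Step 3
Reactants: 5 (S)-(+)-carvone
Product: 7 trans-6-hydroxycarvone, via potassium dienolate 6 (not isolated)
Conditions: KN(SiMe3)2, THF, −78 °C; then 2-(phenylsulfonyl)-3-phenyloxaziridine, −78 °C; aq. NH4Cl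
Reagents that add atoms: 2-(phenylsulfonyl)-3-phenyloxaziridine, O=S(=O)(c1ccccc1)N1OC1c1ccccc1
Why: Kinetic α'-deprotonation of the enone and electrophilic enolate hydroxylation by the N-sulfonyloxaziridine (anti to the isopropenyl group) put oxygen on the carbon that becomes C8, and its configuration is irrelevant because step 5 erases it.

Step 4
Reactants: 7 trans-6-hydroxycarvone
Product: 8 1-methyl-1,6-diol
Conditions: MeLi (3 equiv), THF, −78 to −20 °C; aq. NH4Cl
Reagents that add atoms: methyllithium, [Li]C
Why: Methyllithium deprotonates the hydroxyl and then adds 1,2 to the enone carbonyl (organolithium addition), bringing in the future C2 methyl group, and the new carbinol centre is also erased in step 5.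

Step 5
Reactants: 8 1-methyl-1,6-diol
Product: 9 (2R,4Z)-5-methyl-6-oxo-2-(prop-1-en-2-yl)hept-4-enal
Conditions: Pb(OAc)4, NaHCO3, CH2Cl2, −20 °C; filtered and used at once
Reagents that add atoms: none
Why: Criegee glycol cleavage breaks the ring bond between the two carbinol carbons, so the methyl ketone keeps the cis (Z) C4=C5 geometry enforced by the cyclohexene and the aldehyde carbon becomes C8 next to the untouched C7 stereocentre from carvone.

Step 6
Reactants: 9 keto aldehyde; 4 vinyl iodide
Product: 10 allylic alcohol (8-OH, E-C9=C10, C1–OTBS)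
Conditions: CrCl2 (4 equiv), NiCl2 (2 mol %), DMSO, rt
Reagents that add atoms: none
Why: The Nozaki–Hiyama–Kishi alkenylchromium addition is selective for the aldehyde over the methyl ketone and mild enough to spare C7, and Felkin–Anh attack with the isopropenyl group as the large substituent should favour the 7,8-anti alcohol with C8 as in 26.

Step 7
Reactants: 10 allylic alcohol
Product: 11 C8 senecioate
Conditions: 3-methylbut-2-enoyl chloride, pyridine, DMAP (cat.), CH2Cl2, 0 °C
Reagents that add atoms: 3-methylbut-2-enoyl chloride, CC(C)=CC(=O)Cl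
Why: Acylation of the secondary allylic alcohol places the C8 ester of the target before any neighbouring hydroxyl exists, and pyridine in place of a trialkylamine limits deconjugation through the vinylketene.

Step 8
Reactants: 11 C8 senecioate
Product: 12 primary allylic alcohol
Conditions: HF·pyridine, pyridine, THF, 0 °C to rt
Reagents that add atoms: none
Why: Buffered fluoride cleaves the primary silyl ether without touching the ester, the enone or the alkenes, freeing the hydroxyl that directs the next step.

Step 9
Reactants: 12 primary allylic alcohol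
Product: 13 (9S,10S)-9,10-epoxy alcohol
Conditions: Ti(OiPr)4 (0.3 equiv), L-(+)-diethyl tartrate (0.36 equiv), tBuOOH, 4 Å MS, CH2Cl2, −20 °C
Reagents that add atoms: tert-butyl hydroperoxide, CC(C)(C)OO
Why: Katsuki–Sharpless asymmetric epoxidation touches only the alkene bound through the primary allylic hydroxyl, and the L-(+)-tartrate ligand should set C9 (final configuration) and C10 (to be inverted) by reagent control as the trans epoxide.

Step 10
Reactants: 13 epoxy alcohol
Product: 14 1,9,10-triol
Conditions: HClO4 (5 mol %), THF–H2O (3:1), 0 °C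
Reagents that add atoms: water, O
Why: Acid-catalysed epoxide hydrolysis opens the trisubstituted oxirane at the tertiary C10 with inversion while C9–O is retained, giving the 9,10-erythro diol of the target, and participation by the C8 ester carbonyl would enter C10 from the same side.

Step 11
Reactants: 14 triol
Product: 15 1,9-bis(triethylsilyl) ether
Conditions: TESCl (2.3 equiv), imidazole, DMAP (cat.), DMF, 0 °C to rt
Reagents that add atoms: chlorotriethylsilane, CC[Si](CC)(CC)Cl
Why: Chlorosilane/imidazole silylation takes the primary and secondary hydroxyls and leaves the tertiary C10 hydroxyl free, and the C9 silyl ether then blocks acyl migration from O8 until the last step.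

Step 12
Reactants: 15 bis(triethylsilyl) ether
Product: 17 seco Z-enone methyl ketone aldehyde, via alkoxysulfonium chloride 16 (not isolated)
Conditions: (COCl)2, DMSO, CH2Cl2, −78 to −40 °C; then Et3N, −78 to 0 °C
Reagents that add atoms: dimethyl sulfoxide, CS(C)=O (kept by 16 only)
Why: Under Swern conditions a primary triethylsilyl ether is cleaved by the chlorosulfonium salt and oxidised in the same flask while the secondary silyl ether and the tertiary alcohol persist, which should give the non-enolisable C1 aldehyde directly.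

Step 13
Reactants: 17 seco Z-enone methyl ketone aldehyde
Product: 19 ten-membered 1-hydroxy-3-ketone, via dilithium alkoxide enolate 18 (not isolated)
Conditions: LiN(SiMe3)2 (2.2 equiv), THF, −78 °C, 17 added by syringe pump to 0.003 M; AcOH quench at −78 °C
Reagents that add atoms: none
Why: LiN(SiMe3)2 first turns the C10 hydroxyl into its lithium alkoxide and then removes a proton from the C2 methyl group (kinetic α' enolate 18), whose carbon adds to the C1 aldehyde; the closest known reaction type is the macrocyclising lithium aldol addition of a methyl ketone to a non-enolisable aldehyde. The ten-membered ring closes in a 10-(enolendo)-exo-trig mode, helped by the Z C4=C5 bond, which already holds C3 and C6 cis, and by the substituents on C7–C10. The new C1 stereocentre is controlled by the C10 alkoxide: lithium bridges O10 and the aldehyde oxygen (Cram chelate), so the enolate should enter past the C10 methyl group and give the (1S) carbinol, the epimer that becomes the cis 1,10-epoxide by inversion, whereas the Felkin–Anh mode would lead to the trans epoxide. The step needs chemoselectivity (C1 can only be the electrophile because C10 bears no hydrogen, and the C8 ester is far less electrophilic) and site-selective deprotonation (CH3 rather than the γ-CH2 at C6), both secured by the hindered amide base at −78 °C. High dilution suppresses oligomers, and the cold acidic quench forestalls retro-aldol cleavage and silyl or acyl transfer to the alkoxides.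

Step 14
Reactants: 19 ten-membered 1-hydroxy-3-ketone
Product: 20 1-O-(benzyloxyacetyl)-1,3-anti-diol
Conditions: 2-(benzyloxy)acetaldehyde (4 equiv), SmI2 (0.3 equiv), THF, −10 °C
Reagents that add atoms: 2-(benzyloxy)acetaldehyde, O=CCOCc1ccccc1
Why: In the Evans–Tishchenko reduction the samarium-bound hemiacetal at O1 delivers hydride to the C3 carbonyl through a six-membered chair, which should give the 1,3-anti (3S) allylic alcohol and leave the acyl group on O1, so the two hydroxyls are told apart in the same step.

Step 15
Reactants: 20 allylic alcohol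
Product: 21 4,5-epoxy alcohol
Conditions: VO(acac)2 (5 mol %), tBuOOH, CH2Cl2, 0 °C
Reagents that add atoms: tert-butyl hydroperoxide, CC(C)(C)OO
Why: Vanadium-catalysed hydroxyl-directed epoxidation attacks only the C4=C5 alkene and delivers oxygen syn to the C3 hydroxyl in the conformer with C3–H in the alkene plane (least 1,3-allylic strain with C6), which is also the outer face of the Z-cycloalkene, setting C4 and C5 as in 26.

Step 16
Reactants: 21 epoxy alcohol
Product: 22 C3 angelate
Conditions: (Z)-2-methylbut-2-enoic acid, 2,4,6-trichlorobenzoyl chloride, Et3N, toluene, rt; then 21, 75 °C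
Reagents that add atoms: (Z)-2-methylbut-2-enoic acid, C/C=C(/C)C(=O)O
Why: Yamaguchi-type esterification through the mixed 2,4,6-trichlorobenzoic anhydride, run without a nucleophilic catalyst, acylates the secondary C3 hydroxyl with retention of the Z geometry, and the tertiary C10 hydroxyl is too hindered to react.

Step 17
Reactants: 22 C3 angelate
Product: 23 1,10-diol
Conditions: NH3 (7 M in MeOH), 0 °C
Reagents that add atoms: none
Why: Ammonolysis removes the α-alkoxyacetate, which is far more electrophilic than the hindered conjugated angelate and senecioate, under conditions too weakly basic for acyl migration or epoxide opening.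

Step 18
Reactants: 23 1,10-diol
Product: 25 9-O-triethylsilyl bis-epoxide, via mesylate 24 (not isolated)
Conditions: MsCl, Et3N, CH2Cl2, −20 °C; then DBU, 0 °C to rt
Reagents that add atoms: methanesulfonyl chloride, CS(=O)(=O)Cl (kept by 24 only)
Why: Sulfene-type mesylation acts only on the secondary C1 hydroxyl, and the amidine base then lets O10 displace the mesylate in a 3-exo-tet Williamson closure with inversion at C1, giving the cis 1,10-epoxide without β-elimination because C3 is no longer a ketone.

Step 19
Reactants: 25 9-O-triethylsilyl bis-epoxide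
Product: 26 CNP0320216.1
Conditions: HF·pyridine, pyridine, THF, 0 °C
Reagents that add atoms: none
Why: Pyridine-buffered HF·pyridine removes the secondary triethylsilyl ether under non-basic conditions, so neither the epoxides nor the C8 ester beside the liberated C9 hydroxyl should be disturbed.

**Compound list**

1 | prop-2-yn-1-ol | C#CCO | starting material
2 | (E)-alkenylalane, dimethylaluminium 3-(dimethylalumanyl)-2-methylprop-2-en-1-olate | C[Al](C)/C=C(\C)CO[Al](C)C | intermediate (not isolated)
3 | (E)-3-iodo-2-methylprop-2-en-1-ol | I/C=C(\C)CO | intermediate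
4 | (E)-tert-butyl[(3-iodo-2-methylprop-2-en-1-yl)oxy]dimethylsilane | I/C=C(\C)CO[Si](C)(C)C(C)(C)C | intermediate
5 | (S)-(+)-carvone, (5S)-2-methyl-5-(prop-1-en-2-yl)cyclohex-2-en-1-one | CC1=CC[C@H](C(C)=C)CC1=O | starting material
6 | potassium kinetic (α') dienolate of 5 | CC1=CC[C@H](C(C)=C)C=C1O[K] | intermediate (not isolated)
7 | trans-6-hydroxycarvone, (5R,6R)-6-hydroxy-2-methyl-5-(prop-1-en-2-yl)cyclohex-2-en-1-one | CC1=CC[C@H](C(C)=C)[C@@H](O)C1=O | intermediate
8 | (5R,6R)-1,2-dimethyl-5-(prop-1-en-2-yl)cyclohex-2-ene-1,6-diol (carvone locants; either C1 epimer) | CC1=CC[C@H](C(C)=C)[C@@H](O)C1(C)O | intermediate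
9 | (2R,4Z)-5-methyl-6-oxo-2-(prop-1-en-2-yl)hept-4-enal (C2–C8; aldehyde = C8) | CC(=O)/C(C)=C\C[C@H](C(C)=C)C=O | intermediate
10 | (3Z,6R,7R,8E)-10-[(tert-butyldimethylsilyl)oxy]-7-hydroxy-3,9-dimethyl-6-(prop-1-en-2-yl)deca-3,8-dien-2-one (C7, C8 as in 26) | CC(=O)/C(C)=C\C[C@H](C(C)=C)[C@H](O)/C=C(\C)CO[Si](C)(C)C(C)(C)C | intermediate
11 | 3-methylbut-2-enoate of 10 at O8 | CC(=O)/C(C)=C\C[C@H](C(C)=C)[C@H](OC(=O)C=C(C)C)/C=C(\C)CO[Si](C)(C)C(C)(C)C | intermediate
12 | desilylated 11, primary E-allylic alcohol at C1 | CC(=O)/C(C)=C\C[C@H](C(C)=C)[C@H](OC(=O)C=C(C)C)/C=C(\C)CO | intermediate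
13 | (9S,10S)-9,10-epoxide of 12 (trans epoxide, CH2OH on C10) | CC(=O)/C(C)=C\C[C@H](C(C)=C)[C@H](OC(=O)C=C(C)C)[C@@H]1O[C@@]1(C)CO | intermediate
14 | 1,9,10-triol, 9,10-erythro (C9 as in 26, C10 inverted relative to 13) | CC(=O)/C(C)=C\C[C@H](C(C)=C)[C@H](OC(=O)C=C(C)C)[C@H](O)[C@](C)(O)CO | intermediate
15 | 1,9-bis(triethylsilyl) ether of 14, C10–OH free | CC(=O)/C(C)=C\C[C@H](C(C)=C)[C@H](OC(=O)C=C(C)C)[C@H](O[Si](CC)(CC)CC)[C@](C)(O)CO[Si](CC)(CC)CC | intermediate
16 | C1 alkoxydimethylsulfonium chloride | CC(=O)/C(C)=C\C[C@H](C(C)=C)[C@H](OC(=O)C=C(C)C)[C@H](O[Si](CC)(CC)CC)[C@](C)(O)CO[S+](C)C.[Cl-] | intermediate (not isolated)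
17 | seco Z-enone methyl ketone aldehyde (7R,8S,9S,10S): 8-O-senecioyl, 9-O-triethylsilyl, 10-hydroxy | CC(=O)/C(C)=C\C[C@H](C(C)=C)[C@H](OC(=O)C=C(C)C)[C@H](O[Si](CC)(CC)CC)[C@](C)(O)C=O | intermediate (key-step precursor)
18 | dilithium C10 alkoxide / C2=C3 enolate of 17 | C=C(O[Li])/C(C)=C\C[C@H](C(C)=C)[C@H](OC(=O)C=C(C)C)[C@H](O[Si](CC)(CC)CC)[C@](C)(O[Li])C=O | intermediate (not isolated)
19 | ten-membered 1-hydroxy-3-ketone (1S,7R,8S,9S,10R), Z C4=C5, 10-hydroxy, 9-O-triethylsilyl, 8-O-senecioyl | C=C(C)[C@H]1C/C=C(C)\C(=O)C[C@H](O)[C@@](C)(O)[C@@H](O[Si](CC)(CC)CC)[C@H]1OC(=O)C=C(C)C | intermediate (key-step product)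
20 | (3S)-3-hydroxy-1-O-(benzyloxyacetyl) derivative of 19 (1,3-anti) | C=C(C)[C@H]1C/C=C(C)\[C@@H](O)C[C@H](OC(=O)COCc2ccccc2)[C@@](C)(O)[C@@H](O[Si](CC)(CC)CC)[C@H]1OC(=O)C=C(C)C | intermediate
21 | 4,5-epoxide of 20 (cis epoxide syn to 3-OH; C4, C5 as in 26) | C=C(C)[C@H]1C[C@@H]2O[C@]2(C)[C@@H](O)C[C@H](OC(=O)COCc2ccccc2)[C@@](C)(O)[C@@H](O[Si](CC)(CC)CC)[C@H]1OC(=O)C=C(C)C | intermediate
22 | 3-O-angeloyl derivative of 21 | C=C(C)[C@H]1C[C@@H]2O[C@]2(C)[C@@H](OC(=O)/C(C)=C\C)C[C@H](OC(=O)COCc2ccccc2)[C@@](C)(O)[C@@H](O[Si](CC)(CC)CC)[C@H]1OC(=O)C=C(C)C | intermediate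
23 | 1,10-diol (C1–OH secondary, C10–OH tertiary) | C=C(C)[C@H]1C[C@@H]2O[C@]2(C)[C@@H](OC(=O)/C(C)=C\C)C[C@H](O)[C@@](C)(O)[C@@H](O[Si](CC)(CC)CC)[C@H]1OC(=O)C=C(C)C | intermediate
24 | C1 methanesulfonate of 23 | C=C(C)[C@H]1C[C@@H]2O[C@]2(C)[C@@H](OC(=O)/C(C)=C\C)C[C@H](OS(C)(=O)=O)[C@@](C)(O)[C@@H](O[Si](CC)(CC)CC)[C@H]1OC(=O)C=C(C)C | intermediate (not isolated)
25 | 9-O-triethylsilyl ether of 26 (cis 1,10- and 4,5-epoxides) | C=C(C)[C@H]1C[C@@H]2O[C@]2(C)[C@@H](OC(=O)/C(C)=C\C)C[C@H]2O[C@@]2(C)[C@@H](O[Si](CC)(CC)CC)[C@H]1OC(=O)C=C(C)C | intermediate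
26 | CNP0320216.1, (1R,3S,4S,5S,7R,8S,9S,10S)-3-angeloyloxy-1,10:4,5-diepoxy-9-hydroxy-8-senecioyloxy-7-isopropenyl-4,10-dimethylcyclodecane | C=C(C)[C@H]1C[C@@H]2O[C@]2(C)[C@@H](OC(=O)/C(C)=C\C)C[C@H]2O[C@@]2(C)[C@@H](O)[C@H]1OC(=O)C=C(C)C | target

**Count.** Total: 19 steps. Longest linear sequence: 17 steps (5 to 26, steps 3–19).

**Steps most likely to fail**

1. Step 13 (key step). The ten-membered ring is at the limit of aldol macrocyclisation: intermolecular addition may outrun ring closure, the aldolate may reopen by retro-aldol, the C9 silyl or C8 acyl group may move to the C10 alkoxide, and the enolate may take the wrong aldehyde face. The fallback sets out from 17 and returns at 19, and forms the same C1–C2 bond by a samarium Reformatsky-type closure without free base. LiN(SiMe3)2 and Me3SiCl trap the kinetic enolate and the C10 alkoxide as the bis(trimethylsilyl) derivative F1. N-bromosuccinimide in THF at −78 °C, followed by a mildly acidic work-up that cleaves the tertiary trimethylsilyl ether, gives the bromomethyl ketone F2. SmI2 in THF at −78 °C under high dilution reduces the C–Br bond to a trivalent samarium enolate, which should add to the aldehyde within a samarium chelate and give 19.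

2. Step 10. The oxirane may open at C9 instead of C10, the C10 centre may lose configuration through an open cation, and the C8 acyl group may wander to O9 or O10 after participation. The fallback sets out from 13 and returns at 17, and delivers the C10 oxygen intramolecularly. Boc2O gives the tert-butyl carbonate F3. BF3·OEt2 at −40 °C makes the carbonate carbonyl attack C10 in a 5-exo mode with inversion and loss of 2-methylpropene, giving the cyclic 1,10-carbonate F4 with a free C9 hydroxyl. TESOTf and 2,6-lutidine give the silyl ether F5. K2CO3 in MeOH at 0 °C opens the carbonate to the 1,10-diol F6. Dess–Martin oxidation of the primary alcohol then gives 17.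

3. Step 6. Facial selectivity on the α-branched aldehyde may be poor, and C7 may epimerise by enolisation of 9. The fallback sets out from 9 and 4 and returns at 11. The C8-epimeric alcohol F7 that forms beside 10 is separated and esterified under Mitsunobu conditions (3-methylbut-2-enoic acid, PPh3, diisopropyl azodicarboxylate), which inverts C8 and gives 11 directly, so that both epimers converge.

**Further compounds**

F1 | step 13 | bis(trimethylsilyl) derivative of 17 (C2=C3 silyl enol ether, C10–OSiMe3) | C=C(O[Si](C)(C)C)/C(C)=C\C[C@H](C(C)=C)[C@H](OC(=O)C=C(C)C)[C@H](O[Si](CC)(CC)CC)[C@](C)(O[Si](C)(C)C)C=O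
F2 | step 13 | bromomethyl ketone of 17 (C2–Br, C10–OH free) | BrCC(=O)/C(C)=C\C[C@H](C(C)=C)[C@H](OC(=O)C=C(C)C)[C@H](O[Si](CC)(CC)CC)[C@](C)(O)C=O
F3 | step 10 | C1 tert-butyl carbonate of 13 | CC(=O)/C(C)=C\C[C@H](C(C)=C)[C@H](OC(=O)C=C(C)C)[C@@H]1O[C@@]1(C)COC(=O)OC(C)(C)C
F4 | step 10 | cyclic 1,10-carbonate with free C9 hydroxyl | CC(=O)/C(C)=C\C[C@H](C(C)=C)[C@H](OC(=O)C=C(C)C)[C@H](O)[C@@]1(C)COC(=O)O1
F5 | step 10 | 9-O-triethylsilyl cyclic 1,10-carbonate | CC(=O)/C(C)=C\C[C@H](C(C)=C)[C@H](OC(=O)C=C(C)C)[C@H](O[Si](CC)(CC)CC)[C@@]1(C)COC(=O)O1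
F6 | step 10 | 9-O-triethylsilyl 1,10-diol | CC(=O)/C(C)=C\C[C@H](C(C)=C)[C@H](OC(=O)C=C(C)C)[C@H](O[Si](CC)(CC)CC)[C@](C)(O)CO
F7 | step 6 | C8 epimer of 10 | CC(=O)/C(C)=C\C[C@H](C(C)=C)[C@@H](O)/C=C(\C)CO[Si](C)(C)C(C)(C)C
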